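**Plan**
1. Retrosynthesis: the four SEM groups come off first. The first cut is the bond between benzene carbon C3 (flanked by the two C–OH carbons C2 and C4) and the benzylic CH2. The second cut is the benzene C1–C(=O) bond of the diaryl ketone. Both pyrrole parts then trace back to one building block, 4,5-dichloro-2-(trichloroacetyl)pyrrole.
2. Enabling feature: in the chain C3(benzene)–CH2–CH2–C(=O)–C2(pyrrole) the aryl carbon sits β to the ketone, so the three chain carbons are the opened form of a 1-(pyrrol-2-yl)cyclopropanol. This temporary three-membered ring turns the normally electrophilic β-carbon into a palladium homoenolate. The homoenolate can be joined to an electrophilic C3–I carbon, a union of like polarity by polarity reversal.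
3. The C3–I handle follows from the same pattern: C3 is ortho to both phenol oxygens and the C2–OH is chelated to the aryl ketone, which steers iodination to C3.
4. Forward order: the pyrrole is chlorinated. Branch A runs ester, N-SEM, Kulinkovich cyclopropanol. Branch B runs acid, Friedel–Crafts acylation of resorcinol, C3 iodination, tris-SEM protection. Ring-opening cross-coupling and global SEM removal follow. No ring of the target is built; the benzene and pyrrole rings are bought.
5. Stereochemistry: the target has no stereocentre and no stereogenic double bond, so nothing has to be controlled.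

Key step: step 9

Remark: SEM = 2-(trimethylsilyl)ethoxymethyl; the target is taken in the open-chain hydroxy-ketone form drawn, not as its cyclic hemiketal.

**Step 1**
Reactants: 1 2,2,2-trichloro-1-(1H-pyrrol-2-yl)ethan-1-one
Product: 2 2,2,2-trichloro-1-(4,5-dichloro-1H-pyrrol-2-yl)ethan-1-one
Conditions: SO2Cl2 (2.3 equiv), CHCl3, 0 °C → reflux
Reagents that add atoms: sulfuryl chloride, O=S(=O)(Cl)Cl
Why: Electrophilic aromatic chlorination, in which the 2-trichloroacetyl group sends the first chlorine to C4 and the second to the remaining α-position C5, while the then strongly deactivated C3 should stay free.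

**Step 2**
Reactants: 2 2,2,2-trichloro-1-(4,5-dichloro-1H-pyrrol-2-yl)ethan-1-one
Product: 3 methyl 4,5-dichloro-1H-pyrrole-2-carboxylate
Conditions: NaOMe (0.3 equiv), MeOH, 0 °C → rt
Reagents that add atoms: methanol, CO
Why: Haloform-type acyl substitution, in which methoxide adds to the ketone and the expelled trichloromethyl anion is protonated by methanol, which regenerates the base.

**Step 3**
Reactants: 3 methyl 4,5-dichloro-1H-pyrrole-2-carboxylate
Product: 4 methyl 4,5-dichloro-1-{[2-(trimethylsilyl)ethoxy]methyl}-1H-pyrrole-2-carboxylate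
Conditions: NaH (1.2 equiv), SEMCl (1.2 equiv), DMF, 0 °C → rt
Reagents that add atoms: 2-(trimethylsilyl)ethoxymethyl chloride (SEMCl), C[Si](C)(C)CCOCCl
Why: SN2 N-alkylation of the sodium pyrrolide, which removes the acidic N–H that would quench the Grignard reagent in step 4 and bind palladium in step 9.

**Step 4**
Reactants: 4 methyl 4,5-dichloro-1-{[2-(trimethylsilyl)ethoxy]methyl}-1H-pyrrole-2-carboxylate
Product: 5 1-(4,5-dichloro-1-{[2-(trimethylsilyl)ethoxy]methyl}-1H-pyrrol-2-yl)cyclopropan-1-ol
Conditions: EtMgBr (3.0 equiv), Ti(OiPr)4 (0.3 equiv), THF, 0 °C → rt; aq. NH4Cl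
Reagents that add atoms: ethylmagnesium bromide, CC[Mg]Br
Why: Kulinkovich cyclopropanation, in which the titanacyclopropane formed from EtMgBr and Ti(OiPr)4 acts as a 1,2-dicarbanion toward the ester, while the pyrrolyl chlorides and the SEM aminal are inert to it.

**Step 5**
Reactants: 2 2,2,2-trichloro-1-(4,5-dichloro-1H-pyrrol-2-yl)ethan-1-one
Product: 6 4,5-dichloro-1H-pyrrole-2-carboxylic acid
Conditions: NaOH (3 equiv), THF/H2O, rt; then 1 M HCl
Reagents that add atoms: sodium hydroxide, [Na+].[OH-]
Why: Haloform-type hydrolysis of the trichloromethyl ketone, with trichloromethyl anion as the leaving group, followed by acidification of the carboxylate.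

**Step 6**
Reactants: 6 4,5-dichloro-1H-pyrrole-2-carboxylic acid; 7 resorcinol
Product: 9 (4,5-dichloro-1H-pyrrol-2-yl)(2,4-dihydroxyphenyl)methanone, via acid chloride 8 (not isolated)
Conditions: (COCl)2 (1.3 equiv), DMF (cat.), CH2Cl2, rt, evaporate; then 7 (1.5 equiv), AlCl3 (3.5 equiv), 1,2-dichloroethane, 0 → 60 °C; ice/1 M HCl
Reagents that add atoms: none
Why: Friedel–Crafts acylation of resorcinol at C4 (para to one OH, ortho to the other), in which any O-acylated material is carried on by Fries rearrangement under the same Lewis acid and the new ketone deactivates the ring against a second acylation.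

**Step 7**
Reactants: 9 (4,5-dichloro-1H-pyrrol-2-yl)(2,4-dihydroxyphenyl)methanone
Product: 10 (4,5-dichloro-1H-pyrrol-2-yl)(2,4-dihydroxy-3-iodophenyl)methanone
Conditions: I2 (0.4 equiv), HIO3 (0.2 equiv), EtOH/H2O, rt
Reagents that add atoms: iodine, II; iodic acid, OI(=O)=O
Why: Electrophilic aromatic iodination with I2/HIO3, which in 2,4-dihydroxyaryl ketones should attack C3 (ortho to both oxygens, favoured by the bond fixation of the chelated 2-OH/ketone unit) rather than C5, as known for resacetophenone, while the acylated dichloropyrrole is too electron-poor to compete.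

**Step 8**
Reactants: 10 (4,5-dichloro-1H-pyrrol-2-yl)(2,4-dihydroxy-3-iodophenyl)methanone
Product: 11 (4,5-dichloro-1-SEM-1H-pyrrol-2-yl)[3-iodo-2,4-bis(SEM-oxy)phenyl]methanone
Conditions: NaH (3.6 equiv), SEMCl (3.6 equiv), DMF, 0 °C → rt
Reagents that add atoms: 2-(trimethylsilyl)ethoxymethyl chloride (SEMCl), C[Si](C)(C)CCOCCl
Why: Williamson-type O,O,N-trialkylation of the trisodium salt, in which full deprotonation breaks the chelate of the 2-OH, the reactive chloromethyl ether reaches even this hindered oxygen, and the non-enolisable ketone and the C–I bond are untouched.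

**Step 9**
Reactants: 11 (4,5-dichloro-1-SEM-1H-pyrrol-2-yl)[3-iodo-2,4-bis(SEM-oxy)phenyl]methanone; 5 1-(4,5-dichloro-1-{[2-(trimethylsilyl)ethoxy]methyl}-1H-pyrrol-2-yl)cyclopropan-1-ol (1.3 equiv)
Product: 12 tetra-SEM-dihydrotetrachlorizine, i.e. 1-(4,5-dichloro-1-SEM-pyrrol-2-yl)-3-[3-(4,5-dichloro-1-SEM-pyrrole-2-carbonyl)-2,6-bis(SEM-oxy)phenyl]propan-1-one
Conditions: Pd(OAc)2 (5 mol %), RuPhos (10 mol %), Cs2CO3 (2 equiv), toluene, 70 °C, Ar
Reagents that add atoms: none
Why: Pd(0) inserts into the C3–I bond of 11, carbonate-assisted exchange of iodide for the tertiary alkoxide of 5 is followed by strain-releasing β-carbon elimination to the carbonyl-chelated palladium homoenolate Ar–Pd–CH2CH2C(=O)(pyrrolyl), and C(sp2)–C(sp3) reductive elimination forms the aryl–CH2 bond. The closest known reaction type is the palladium-catalysed ring-opening arylation of 1-substituted cyclopropanols with aryl halides (ketone homoenolate cross-coupling), here only applied to a heteroaryl carbinol and a 2,6-dialkoxyaryl iodide. The polarity reversal is that the ketone β-carbon, an acceptor site at the enone level, reacts as the carbon nucleophile with the electrophilic iodide-bearing ring carbon, while the ketone itself appears only in this step and never has to be carried as an enolisable or Michael-accepting group. No ring is closed (the three-membered helper ring is opened) and no stereocentre is formed; the two CH2 groups of 5 are equivalent, so cleavage of either C–C bond gives the same homoenolate. The step needs C–I to react before the four pyrrolyl C–Cl bonds, which is secured by the far faster oxidative addition of an aryl iodide at 70 °C compared with chlorides on π-excessive pyrroles. It also needs reductive elimination to outrun β-hydride elimination, which should be favoured by the bulky biarylphosphine, by the steric pressure of the two ortho OSEM groups and by the O→Pd chelate that holds the α-hydrogens out of a syn-coplanar arrangement, and the SEM groups keep all O–H and N–H sites from consuming base or binding palladium.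

**Step 10**
Reactants: 12 tetra-SEM-dihydrotetrachlorizine
Product: 13 dihydrotetrachlorizine
Conditions: TBAF (10 equiv), ethylenediamine (6 equiv), THF, 65 °C; then 1 M HCl to pH 4
Reagents that add atoms: none
Why: Fluoride-induced fragmentation of the SEM groups (attack at silicon, loss of ethene and formaldehyde, with ketone-stabilised aryloxide and acylpyrrolide leaving groups) is the standard SEM cleavage, ethylenediamine binds the formaldehyde before it can hydroxymethylate the free C5 of the resorcinolate, and acidification returns the open-chain hydroxy ketone.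

**Compound list**
1 | 2,2,2-trichloro-1-(1H-pyrrol-2-yl)ethan-1-one | O=C(c1ccc[nH]1)C(Cl)(Cl)Cl | starting material
2 | 2,2,2-trichloro-1-(4,5-dichloro-1H-pyrrol-2-yl)ethan-1-one | O=C(c1cc(Cl)c(Cl)[nH]1)C(Cl)(Cl)Cl | intermediate
3 | methyl 4,5-dichloro-1H-pyrrole-2-carboxylate | COC(=O)c1cc(Cl)c(Cl)[nH]1 | intermediate
4 | methyl 4,5-dichloro-1-{[2-(trimethylsilyl)ethoxy]methyl}-1H-pyrrole-2-carboxylate | COC(=O)c1cc(Cl)c(Cl)n1COCC[Si](C)(C)C | intermediate
5 | 1-(4,5-dichloro-1-{[2-(trimethylsilyl)ethoxy]methyl}-1H-pyrrol-2-yl)cyclopropan-1-ol | OC1(CC1)c1cc(Cl)c(Cl)n1COCC[Si](C)(C)C | intermediate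
6 | 4,5-dichloro-1H-pyrrole-2-carboxylic acid | OC(=O)c1cc(Cl)c(Cl)[nH]1 | intermediate
7 | resorcinol (benzene-1,3-diol) | Oc1cccc(O)c1 | starting material
8 | 4,5-dichloro-1H-pyrrole-2-carbonyl chloride | ClC(=O)c1cc(Cl)c(Cl)[nH]1 | intermediate
9 | (4,5-dichloro-1H-pyrrol-2-yl)(2,4-dihydroxyphenyl)methanone | O=C(c1ccc(O)cc1O)c1cc(Cl)c(Cl)[nH]1 | intermediate
10 | (4,5-dichloro-1H-pyrrol-2-yl)(2,4-dihydroxy-3-iodophenyl)methanone | O=C(c1ccc(O)c(I)c1O)c1cc(Cl)c(Cl)[nH]1 | intermediate
11 | (4,5-dichloro-1-SEM-1H-pyrrol-2-yl)[3-iodo-2,4-bis(SEM-oxy)phenyl]methanone | O=C(c1ccc(OCOCC[Si](C)(C)C)c(I)c1OCOCC[Si](C)(C)C)c1cc(Cl)c(Cl)n1COCC[Si](C)(C)C | intermediate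
12 | tetra-SEM-dihydrotetrachlorizine | O=C(CCc1c(OCOCC[Si](C)(C)C)ccc(C(=O)c2cc(Cl)c(Cl)n2COCC[Si](C)(C)C)c1OCOCC[Si](C)(C)C)c1cc(Cl)c(Cl)n1COCC[Si](C)(C)C | intermediate
13 | dihydrotetrachlorizine | O=C(CCc1c(O)ccc(C(=O)c2cc(Cl)c(Cl)[nH]2)c1O)c1cc(Cl)c(Cl)[nH]1 | target

**Total step count:** 10. **Longest linear sequence:** 7 (steps 1, 5, 6, 7, 8, 9, 10).

**Steps most likely to fail**

Step 9. At the doubly ortho-substituted arylpalladium centre, alkoxide exchange may be slow. β-Hydride elimination from the homoenolate may then outrun reductive elimination, which would waste the cyclopropanol and hydrodeiodinate the aryl partner. The fallback sets out from 5 and 11 and comes back at 12. It uses the elimination pathway instead of fighting it. Cyclopropanol 5 is oxidised with catalytic Pd(OAc)2 under O2 in DMSO to the vinyl ketone 1-(4,5-dichloro-1-SEM-pyrrol-2-yl)prop-2-en-1-one F1. A Heck reaction of F1 with 11 (Pd(OAc)2, Bu4NCl, NaHCO3, DMF, 70 °C) forms the same aryl–carbon bond and should give the tetra-SEM (E)-enone F2. Conjugate reduction of F2 with [(Ph3P)CuH]6 in toluene, which leaves C–Cl bonds and the diaryl ketone alone, should give 12.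

Step 7. Site selectivity between C3 and C5 of the resorcinol ring may be poor, or iodination may run on to a second substitution. The fallback sets out from acid chloride 8 (made from 6 as in step 6) and comes back at 12. It buys the halogen already in place. Friedel–Crafts acylation of commercial 2-bromo-1,3-dimethoxybenzene with 8 (SnCl4, CH2Cl2, 0 °C) can only occur at the two equivalent positions para/ortho to the methoxy groups. It should give (3-bromo-2,4-dimethoxyphenyl)(4,5-dichloro-1H-pyrrol-2-yl)methanone F3. BBr3 in CH2Cl2 then gives the bromo-resorcinol ketone F4. NaH/SEMCl gives the tris-SEM aryl bromide F5, which enters the ring-opening cross-coupling with 5 at 90 °C to give 12.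

Step 4. The ester is a vinylogous carbamate with an N-substituent next to it. Its insertion into the titanacyclopropane may be sluggish, and simple Grignard addition or recovery of the ester may take over. The fallback sets out from 4 and comes back at 5. It builds the three-membered ring by carbenoid addition instead.
- Ester 4 is converted with MeNHOMe·HCl/iPrMgCl into the N-methoxy-N-methylamide F6.
- MeMgBr gives the methyl ketone F7.
- TMSOTf/Et3N gives the trimethylsilyl enol ether F8.
- Simmons–Smith cyclopropanation (Et2Zn, CH2I2, CH2Cl2, 0 °C) gives the siloxycyclopropane F9.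
- K2CO3 in MeOH at 0 °C frees cyclopropanol 5.

**Further compounds**
F1 | step 9 | 1-(4,5-dichloro-1-{[2-(trimethylsilyl)ethoxy]methyl}-1H-pyrrol-2-yl)prop-2-en-1-one | C=CC(=O)c1cc(Cl)c(Cl)n1COCC[Si](C)(C)C
F2 | step 9 | (E)-1-(4,5-dichloro-1-SEM-pyrrol-2-yl)-3-[3-(4,5-dichloro-1-SEM-pyrrole-2-carbonyl)-2,6-bis(SEM-oxy)phenyl]prop-2-en-1-one | O=C(/C=C/c1c(OCOCC[Si](C)(C)C)ccc(C(=O)c2cc(Cl)c(Cl)n2COCC[Si](C)(C)C)c1OCOCC[Si](C)(C)C)c1cc(Cl)c(Cl)n1COCC[Si](C)(C)C
F3 | step 7 | (3-bromo-2,4-dimethoxyphenyl)(4,5-dichloro-1H-pyrrol-2-yl)methanone | COc1ccc(C(=O)c2cc(Cl)c(Cl)[nH]2)c(OC)c1Br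
F4 | step 7 | (3-bromo-2,4-dihydroxyphenyl)(4,5-dichloro-1H-pyrrol-2-yl)methanone | O=C(c1ccc(O)c(Br)c1O)c1cc(Cl)c(Cl)[nH]1
F5 | step 7 | [3-bromo-2,4-bis(SEM-oxy)phenyl](4,5-dichloro-1-SEM-1H-pyrrol-2-yl)methanone | O=C(c1ccc(OCOCC[Si](C)(C)C)c(Br)c1OCOCC[Si](C)(C)C)c1cc(Cl)c(Cl)n1COCC[Si](C)(C)C
F6 | step 4 | 4,5-dichloro-N-methoxy-N-methyl-1-{[2-(trimethylsilyl)ethoxy]methyl}-1H-pyrrole-2-carboxamide | CON(C)C(=O)c1cc(Cl)c(Cl)n1COCC[Si](C)(C)C
F7 | step 4 | 1-(4,5-dichloro-1-{[2-(trimethylsilyl)ethoxy]methyl}-1H-pyrrol-2-yl)ethan-1-one | CC(=O)c1cc(Cl)c(Cl)n1COCC[Si](C)(C)C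
F8 | step 4 | 2,3-dichloro-1-{[2-(trimethylsilyl)ethoxy]methyl}-5-{1-[(trimethylsilyl)oxy]ethenyl}-1H-pyrrole | C=C(O[Si](C)(C)C)c1cc(Cl)c(Cl)n1COCC[Si](C)(C)C
F9 | step 4 | 2,3-dichloro-1-{[2-(trimethylsilyl)ethoxy]methyl}-5-{1-[(trimethylsilyl)oxy]cyclopropyl}-1H-pyrrole | C[Si](C)(C)OC1(CC1)c1cc(Cl)c(Cl)n1COCC[Si](C)(C)C
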